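The data are calculated for an exercise, noise included.

If two mirror-image substrates are consumed through the same catalyst and reagent, each first order in itself, and neither turns into the other, both logarithms of the fraction left grow by the same time factor. Their ratio therefore stays constant, however the catalyst behaves.

- epsilon: left-handed substrate 0.10 M; right-handed substrate 0.10 M; reagent 0.40 M; precatalyst 2.6 mM; run made earlier
- flask: left-handed substrate 0.10 M; reagent 0.400 M; precatalyst 1.3 mM; right-handed substrate 0.10 M; time 4.0 h

epsilon run (percent of the left-handed substrate and right-handed substrate together charged)

| time / min | left-handed product / % | right-handed product / % |
|---|---|---|
| 10.0 | 8.9 | 3.7 |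
| 20.0 | 17.0 | 9.0 |
| 30.0 | 25.1 | 13.7 |
| 40.0 | 30.1 | 18.4 |
| 50.0 | 34.7 | 20.4 |

(standard deviation of a reading: 0.5 percentage points)

* left-handed product and right-handed product together, in percent of the left-handed substrate and right-handed substrate charged together, at 4.0 h
* excess of left-handed product over right-handed product in the product at 4.0 h
* whether the exchange between left-handed substrate and right-handed substrate keeps pace with the reaction: how far the product's excess at 4.0 h gets from its value without exchange to its value with instant exchange (above 80 % keeps pace, below 20 % hardly takes part, else lags behind)

- catalyst is single-handed; left-handed substrate and right-handed substrate are mirror images of each other, charged as a racemate, each of them at the stated concentration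
- the analysis behind the earlier runs scatters by 0.5 percentage points, standard deviation
- an excess is the difference of the two amounts in percent of their sum
- an excess is below zero if the other one leads
- no earlier run changes the charge of precatalyst; that part of a forecast is a guess

Each substrate was charged as half of the total, so, if neither turns into the other, its fraction left is one minus twice the product percentage. The last reading, where scatter weighs least, gives

ratio = ln(left-handed left) / ln(right-handed left) = 2.26

We carry this reading as the selectivity factor, the logarithm of the fraction left of left-handed substrate over that of right-handed substrate. The readings at 40.0 min and 10.0 min give 2.01 and 2.55, so the earlier run shows scatter around it and no clear fall.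

Now the ladder. Read from the last reading as steady first-order losses without exchange, the earlier run gives left-handed substrate a half-life of 29.3 min and right-handed substrate one of 66.1 min. The new flask holds half the precatalyst. We guess that rate follows the charge, which stretches these rungs to 58.5 min and 132 min. The top rung is the 4.0 h of the flask, longer than both. An exchange too slow to show in 50.0 min stays open, but we reckon without one:

right-handed left = 28.4 % of its charge

left-handed left = right-handed left ^ ratio = 5.83 % of its charge

yield = 82.9 %, excess = 13.6 %

The forecast, a little lower in yield, says 80 %, an excess of 15 % and that exchange hardly takes part, on the ground “So there is no visible exchange”.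

The flask gives 89.6 % with an excess of 19.6 %, above our 82.9 % and 13.6 %, and the exchange lags behind, getting 44 % of the way. Its forward half-life for left-handed substrate, that step alone, is 2.0 h, shorter than the flask's time. With 13 % of the right-handed charge left, the carried ratio puts left-handed substrate at 0.983 % of its charge, but the flask holds 8.0 %.

    reagent + catalyst + left-handed substrate → catalyst + left-handed product (k = 190 L² mol⁻² min⁻¹)
    reagent + catalyst + right-handed substrate → catalyst + right-handed product (k = 95.0 L² mol⁻² min⁻¹)
    left-handed substrate ⇌ right-handed substrate (k = 0.00570 min⁻¹)
    precatalyst ⇌ catalyst (K = 1.40, k = 0.110 min⁻¹)
    2 catalyst ⇌ resting dimer, settled at all times (K = 5700 L mol⁻¹)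
    reagent → decomposition product (k = 9.20 × 10⁻⁵ min⁻¹)

In a neighbour flask, the same but with 0.10 M of reagent, 66 % of the right-handed charge is left, so the ratio gives 39.1 % of the left-handed charge. The computed flask holds 61 %.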